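Remark on the chemistry: locants C1–C20 are cembrane locants throughout. The aldol of step 1 is assumed to give mainly the C11 epimer that is drawn (closed chair transition state); the other C11 epimer would follow the same steps and converge at ketone 26, where C11 is planar.

## The problem

CNP0213029.1 is a cembranoid: a 14-membered carbocycle (C1–C14) bridged by an oxolane (C4–O–C7) and by a seven-membered α-methylene lactone (C16–O–C12 over C15, C1, C14, C13). Its seven stereocentres form three oxygenated pairs (C3/C4, C7/C8, C11/C12) and the lone C1; C4 and C12 are fully substituted carbinol carbons and C8 is a free tertiary alcohol. Within a pair one centre can set the other, but the pairs are far apart and C1 is remote from all of them. C1 therefore has to come from the chiral pool and can only govern what it meets across a small ring. The carbocycle has no C=C, and the latent acrylate is carried as an alkene, so the ring must be closed by a C–C bond whose auxiliary function is removed without hydrogenation. The acrylate is a Michael acceptor and the lactone could move to the C3 hydroxyl as a six-membered lactone, so both come last and C3–OH stays masked until the end. β-Hydroxy ketones on the way can undergo retro-aldol cleavage, and the tertiary ethers do not tolerate strong acid. The feature that invites the key step is C4: a quaternary carbon with a methyl group, the ether oxygen, the C3 carbinol and a two-carbon bridge (C5–C6) to the oxygenated C7. This is what remains when a cyclopropane carbon shifts from a carbinol carbon (C7) onto a C3–C4 epoxide and oxygen is then inserted into the C4–C7 bond of the resulting cyclobutanone.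

## Retrosynthesis

**Lactone C16–O12 and the C3 silyl ether.** Target 38 is traced to its C3 silyl ether 37 and this to seco acid 35 by cutting the C16–O12 bond. The acrylate then appears only in the last steps, and C3–O stays blocked while C16 is activated, which excludes the six-membered lactone. A cut at C1–C2 or C1–C15 would need a C1 nucleophile, or a C2 nucleophile with a β-oxygen, and neither is dependable. The forward step must acylate a tertiary hydroxyl; the seven-membered ring size and the fully substituted C12 help.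

**C16 oxidation level.** Acid 35 comes from enal 34 and this from isopropenyl compound 32 by oxidation of the C16 methyl group. An isopropenyl group survives Grignard reagents, hydrides, Lewis acids and basic peroxide; a carboxyl group would not. In 32 it is the only alkene.

**C11–O and C9–C10.** Triol 32 is the desilylated form of carbinol 31, made from ketone 30 by 1,2-induction from C12. Ketone 30 is the conjugate-reduction product of enone 29, and 29 is opened at C9=C10 to keto aldehyde 26. This cut is preferred to C10–C11 (no stable C10 nucleophile beside the neopentyl C9) and to a C11–C12 pinacol (two centres made at once without control). Compound 26 has one enolisable position (C10) and one non-enolisable aldehyde (C9), and the auxiliary alkene leaves by conjugate hydride. The precursor is acyclic and already holds five stereocentres.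

**Oxolane C7–O and C8–O.** Keto aldehyde 26 goes back through 25, 24 and 23 to oxolane 22, which is cut at C7–O and C8–O to hydroxy alkene 21. A perrhenate ester of the C4 hydroxyl adds both oxygens to one face of the E alkene, so C7 follows from C4 and C8 from the alkene geometry. An epoxide-opening route would need the Z alkene. Compound 21 has two stereocentres and one ring fewer.

**C7=C8 and the C4–O–C7 oxygen.** Compound 21 derives from enoate 19 (via diol 20), the Wittig product of lactol 17 and ylide 18. Lactol 17 is the reduced form of γ-lactone 16, and 16 is the Baeyer–Villiger product of cyclobutanone 15. Oxygen insertion into a four-membered ketone needs only alkaline H2O2, which spares the alkene, and the migrating C4 keeps its configuration.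

**Key disconnection, C4–C5.** Cyclobutanone 15 is the silyl ether of 14, and 14 is cut at C4–C5 to cis epoxy cyclopropanol 13. Forward, the cyclopropane bond C7–C5 shifts to C4 as the epoxide opens. This makes the quaternary C4 with inversion, keeps C3 and turns C7 into the carbonyl group. An aldol union of C3 and C4 would have to control a quaternary centre and its neighbour intermolecularly; here both come from one epoxidation of a Z alkene. The precursor has no quaternary stereocentre.

**Epoxide, cyclopropane, Z alkene.** Compound 13 comes from alkenyl cyclopropanol 12 by hydroxyl-directed asymmetric epoxidation. Compound 12 comes from Z enoate 10 and ethylmagnesium bromide 11 by Kulinkovich cyclopropanation. Enoate 10 (via 9) comes from aldehyde 7 and phosphonate 8 by Still–Gennari olefination.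

**C12–O and C11–C12.** Hydroxy aldehyde 7 is the reduced form of seven-membered lactone 6. Lactone 6 is traced to cyclohexanone 5 by replacing O12 with a C12–C3 bond (Baeyer–Villiger in reverse, retention at C12). Ketone 5 (via 4) is traced to (R)-carvone 1 and acetaldehyde 2 by a reductive aldol. The six-membered ring lets C1 of carvone direct the new C12–C11 bond across the ring, and the temporary lactone turns the ring carbonyl into the C3 aldehyde needed for the olefination. Compounds 1, 2, 8, 11 and 18 supply all twenty carbons.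

## Roads not taken

**Alternative 1:** The ring would be closed at C11–C12 by pinacol coupling. Seco keto-aldehyde A1, with C1 from the chiral pool, is treated with low-valent titanium (TiCl3/Zn–Cu) at high dilution to give diol A2.
- Merits: one step closes the ring and brings in both remaining oxygens, and the start is as cheap as the one used here.
- Weak points: C11 and C12 are created together, far from any controlling centre, so several diastereomers are to be expected. Aldehyde–ketone cross coupling competes with reduction and intermolecular coupling. A2 still needs the tertiary lactonisation.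
- Comparison: for ring closure Alternative 1 is shorter (one step against steps 19–23). The chosen plan sets against this that C12 is fixed before closure, by relay from C1 in a ring (step 1) and a stereoretentive migration (step 3), and C11 afterwards by 1,2-induction. The C3/C4 and C7/C8 pairs of A1 would still need chemistry like steps 8–16.

**Alternative 2:** The oxolane would be the strategic ring. Hydroxy alkene A3, whose C4 carbinol comes from the chiral pool, is cyclised with Re2O7 to A4, cutting C7–O and C8–O.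
- Merits: four stereocentres of a C2–C9 fragment in few steps, a convergent plan and a short longest linear sequence. The step is reliable and the chosen route uses it too (step 16).
- Weak points: C3 must be added to an existing C4 by dihydroxylation of a terminal alkene beside a quaternary carbinol, where reagent control is modest. A4 must then be joined at C9 (neopentyl) and at C2 to the C1 stereocentre; C2 carries a β-oxygen and C1 is not activated.
- Comparison: Alternative 2 is more convergent, a real advantage. The chosen plan sets against it that C3 and C4 come from one stereospecific rearrangement and that C1–C2–C3 never has to be formed, because it is already in 1.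

**Alternative 3:** The lactone would be made first, by Baeyer–Villiger oxidation of cyclohexanone A5 to lactone A6; the C12–C16 bond becomes C12–O–C16 with retention.
- Merits: this is the best answer to the hardest bond of the target, the acyl–oxygen bond to a tertiary carbinol, and in this respect it is better than step 27 here.
- Weak points: A5 needs C1, C11 and C12 in one precursor, with C12 made by an aldol of open facial and simple selectivity. A6 must carry a lactone through two fragment unions, one of them the C3–C4 bond to a quaternary ether carbon. The methylene group is added late to a lactone enolate beside several hydroxyl functions.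
- Comparison: the chosen plan uses the same migratory preference only in a supporting role (step 3) and pays with a late lactonisation onto a tertiary alcohol. It gains the C3/C4 pair from the key step and avoids any intermolecular bond to C4.

Key step: step 9

## Route

Step 1
Reactants: 1 (R)-carvone, (5R)-2-methyl-5-(prop-1-en-2-yl)cyclohex-2-en-1-one; 2 acetaldehyde
Product: 4 (2R,5R)-2-[(1R)-1-hydroxyethyl]-2-methyl-5-(prop-1-en-2-yl)cyclohexan-1-one, via lithium enolate 3 (not isolated)
Conditions: LiBH(s-Bu)3, THF, −78 °C; then MeCHO, −78 °C; aq. NH4Cl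
Reagents that add atoms: none
Why: Reductive aldol: conjugate hydride addition gives the regiodefined enolate 3, which adds to acetaldehyde by axial attack on the half-chair, on the face cis to the equatorial isopropenyl group; this sets the quaternary C12 from C1. C11 follows the closed chair transition state and is erased later.

Step 2
Reactants: 4 (2R,5R)-2-[(1R)-1-hydroxyethyl]-2-methyl-5-(prop-1-en-2-yl)cyclohexan-1-one
Product: 5 (2R,5R)-2-methyl-5-(prop-1-en-2-yl)-2-[(1R)-1-(triethylsilyloxy)ethyl]cyclohexan-1-one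
Conditions: Et3SiCl, imidazole, DMF, 0 °C to rt
Reagents that add atoms: chlorotriethylsilane, CC[Si](Cl)(CC)CC
Why: Silylation of the secondary carbinol blocks retro-aldol cleavage of the β-hydroxy ketone in the next step.

Step 3
Reactants: 5 (2R,5R)-2-methyl-5-(prop-1-en-2-yl)-2-[(1R)-1-(triethylsilyloxy)ethyl]cyclohexan-1-one
Product: 6 (4R,7R)-7-methyl-4-(prop-1-en-2-yl)-7-[(1R)-1-(triethylsilyloxy)ethyl]oxepan-2-one
Conditions: Me3SiOOSiMe3, Me3SiOTf (cat.), CH2Cl2, −40 °C
Reagents that add atoms: bis(trimethylsilyl) peroxide, C[Si](C)(C)OO[Si](C)(C)C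
Why: Baeyer–Villiger oxidation with the silyl peroxide, an oxidant that does not epoxidise isolated alkenes. The fully substituted C12 migrates in preference to the C2 methylene and with retention, so the C12–C3 bond becomes the C12–O bond.

Step 4
Reactants: 6 (4R,7R)-7-methyl-4-(prop-1-en-2-yl)-7-[(1R)-1-(triethylsilyloxy)ethyl]oxepan-2-one
Product: 7 (3R,6R,7R)-6-hydroxy-6-methyl-3-(prop-1-en-2-yl)-7-(triethylsilyloxy)octanal (in equilibrium with its seven-membered lactol)
Conditions: i-Bu2AlH, CH2Cl2, −78 °C; aq. KNaC4H4O6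
Reagents that add atoms: none
Why: Partial reduction of a lactone at low temperature stops at the lactol stage; the seven-membered lactol is largely the open hydroxy aldehyde, which frees the C3 aldehyde and the C12 hydroxyl.

Step 5
Reactants: 7 (3R,6R,7R)-6-hydroxy-6-methyl-3-(prop-1-en-2-yl)-7-(triethylsilyloxy)octanal; 8 ethyl 2-[bis(2,2,2-trifluoroethoxy)phosphoryl]propanoate
Product: 9 ethyl (2Z,5R,8R,9R)-8-hydroxy-2,8-dimethyl-5-(prop-1-en-2-yl)-9-(triethylsilyloxy)dec-2-enoate
Conditions: KN(SiMe3)2, 18-crown-6, THF, −78 °C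
Reagents that add atoms: none
Why: Still–Gennari olefination: the electron-poor phosphonate eliminates quickly from the kinetic adduct and gives the Z trisubstituted enoate (C3=C4). The stabilised anion does not deprotonate the tertiary hydroxyl.

Step 6
Reactants: 9 ethyl (2Z,5R,8R,9R)-8-hydroxy-2,8-dimethyl-5-(prop-1-en-2-yl)-9-(triethylsilyloxy)dec-2-enoate
Product: 10 ethyl (2Z,5R,8R,9R)-2,8-dimethyl-5-(prop-1-en-2-yl)-8,9-bis(triethylsilyloxy)dec-2-enoate
Conditions: Et3SiOTf, 2,6-lutidine, CH2Cl2, −78 to 0 °C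
Reagents that add atoms: triethylsilyl trifluoromethanesulfonate, CC[Si](CC)(CC)OS(=O)(=O)C(F)(F)F
Why: A silyl triflate silylates the tertiary C12 hydroxyl; the ether will later keep this oxygen from chelating during the C11 reduction.

Step 7
Reactants: 10 ethyl (2Z,5R,8R,9R)-2,8-dimethyl-5-(prop-1-en-2-yl)-8,9-bis(triethylsilyloxy)dec-2-enoate; 11 ethylmagnesium bromide
Product: 12 1-[(2Z,5R,8R,9R)-8-methyl-5-(prop-1-en-2-yl)-8,9-bis(triethylsilyloxy)dec-2-en-2-yl]cyclopropan-1-ol
Conditions: Ti(OiPr)4 (30 mol %), THF–Et2O, 0 °C to rt; aq. NH4Cl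
Reagents that add atoms: none
Why: Kulinkovich cyclopropanation: the titanacyclopropane from 11 adds twice to the ester carbonyl and supplies C5 and C6. The α-methyl group disfavours conjugate addition, and silyl ethers and the 1,1-disubstituted alkene are inert.

Step 8
Reactants: 12 1-[(2Z,5R,8R,9R)-8-methyl-5-(prop-1-en-2-yl)-8,9-bis(triethylsilyloxy)dec-2-en-2-yl]cyclopropan-1-ol
Product: 13 1-{(2S,3S)-2-methyl-3-[(2R,5R,6R)-5-methyl-2-(prop-1-en-2-yl)-5,6-bis(triethylsilyloxy)heptyl]oxiran-2-yl}cyclopropan-1-ol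
Conditions: VO(OiPr)3 (cat.), C2-symmetric chiral bishydroxamic acid ligand (cat., antipode chosen for the (2S,3S)-epoxide), t-BuOOH, toluene, 0 °C
Reagents that add atoms: tert-butyl hydroperoxide, CC(C)(C)OO
Why: Hydroxyl-directed asymmetric epoxidation of the allylic cyclopropanol: the chiral vanadium complex selects the alkene face and the Z geometry gives the cis epoxide. The isopropenyl group has no directing hydroxyl and is left alone.

Step 9
Reactants: 13 1-{(2S,3S)-2-methyl-3-[(2R,5R,6R)-5-methyl-2-(prop-1-en-2-yl)-5,6-bis(triethylsilyloxy)heptyl]oxiran-2-yl}cyclopropan-1-ol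
Product: 14 (2R)-2-[(1S,3R,6R,7R)-1-hydroxy-6-methyl-3-(prop-1-en-2-yl)-6,7-bis(triethylsilyloxy)octyl]-2-methylcyclobutan-1-one
Conditions: BF3·OEt2 (30 mol %), CH2Cl2, −78 °C
Reagents that add atoms: none
Why: BF3 coordinates the epoxide oxygen and weakens the C4–O bond; the cyclopropane bond C7–C5 antiperiplanar to it migrates to C4 while the carbinol oxygen becomes the C7 carbonyl group, a semipinacol rearrangement of a 2,3-epoxy alcohol (here a 1-oxiranylcyclopropanol), which is the closest known reaction type. The cyclobutanone ring is closed by enlargement of the cyclopropane through this 1,2-shift (three- to four-membered), not by cyclisation of a chain. The one new stereocentre, quaternary C4, is fixed by the epoxide configuration, because the migrating carbon enters anti to the leaving oxygen (inversion at C4); C3 keeps its C–O bond, so the cis epoxide gives the C3–OH/C4 relationship of the target. The step needs migration of the ring carbon in preference to a hydride shift from C3, to attack of the isopropenyl π bond on C4 (a six-membered ring) and to plain epoxide opening. The substrate secures this: the strained, electron-rich cyclopropanol bond is held in line with the breaking C–O bond, the hydroxyl lone pair pushes, and relief of epoxide strain with carbonyl formation makes the shift faster than any through-space event at −78 °C. The silyl ethers and the 1,1-disubstituted alkene are not affected by a substoichiometric Lewis acid at this temperature.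

Step 10
Reactants: 14 (2R)-2-[(1S,3R,6R,7R)-1-hydroxy-6-methyl-3-(prop-1-en-2-yl)-6,7-bis(triethylsilyloxy)octyl]-2-methylcyclobutan-1-one
Product: 15 (2R)-2-[(1S,3R,6R,7R)-1-(tert-butyldimethylsilyloxy)-6-methyl-3-(prop-1-en-2-yl)-6,7-bis(triethylsilyloxy)octyl]-2-methylcyclobutan-1-one
Conditions: t-BuMe2SiOTf, 2,6-lutidine, CH2Cl2, −78 °C
Reagents that add atoms: tert-butyldimethylsilyl trifluoromethanesulfonate, CC(C)(C)[Si](C)(C)OS(=O)(=O)C(F)(F)F
Why: Silylation of the hindered C3 hydroxyl under non-basic conditions; the ether prevents retro-aldol cleavage in step 11 and keeps O3 out of all later acylations.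

Step 11
Reactants: 15 (2R)-2-[(1S,3R,6R,7R)-1-(tert-butyldimethylsilyloxy)-6-methyl-3-(prop-1-en-2-yl)-6,7-bis(triethylsilyloxy)octyl]-2-methylcyclobutan-1-one
Product: 16 (5R)-5-[(1S,3R,6R,7R)-1-(tert-butyldimethylsilyloxy)-6-methyl-3-(prop-1-en-2-yl)-6,7-bis(triethylsilyloxy)octyl]-5-methyloxolan-2-one
Conditions: 30% aq. H2O2, NaOH, THF–MeOH, 0 °C
Reagents that add atoms: hydrogen peroxide, OO
Why: Baeyer–Villiger oxidation of a strained cyclobutanone by nucleophilic hydroperoxide, which does not touch alkenes. The quaternary C4 migrates with retention, so the ether oxygen enters between C4 and C7.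

Step 12
Reactants: 16 (5R)-5-[(1S,3R,6R,7R)-1-(tert-butyldimethylsilyloxy)-6-methyl-3-(prop-1-en-2-yl)-6,7-bis(triethylsilyloxy)octyl]-5-methyloxolan-2-one
Product: 17 (5R)-5-[(1S,3R,6R,7R)-1-(tert-butyldimethylsilyloxy)-6-methyl-3-(prop-1-en-2-yl)-6,7-bis(triethylsilyloxy)octyl]-5-methyloxolan-2-ol (both anomers)
Conditions: i-Bu2AlH, toluene, −78 °C; aq. KNaC4H4O6
Reagents that add atoms: none
Why: Partial reduction of the γ-lactone to the lactol, a masked C7 aldehyde.

Step 13
Reactants: 17 (5R)-5-[(1S,3R,6R,7R)-1-(tert-butyldimethylsilyloxy)-6-methyl-3-(prop-1-en-2-yl)-6,7-bis(triethylsilyloxy)octyl]-5-methyloxolan-2-ol; 18 ethyl 2-(triphenyl-λ5-phosphanylidene)propanoate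
Product: 19 ethyl (2E,6R,7S,9R,12R,13R)-7-(tert-butyldimethylsilyloxy)-6-hydroxy-2,6,12-trimethyl-9-(prop-1-en-2-yl)-12,13-bis(triethylsilyloxy)tetradec-2-enoate
Conditions: toluene, 90 °C
Reagents that add atoms: none
Why: Wittig reaction of the open hydroxy aldehyde form of the lactol with a stabilised ylide; reversible betaine formation gives the E trisubstituted alkene C7=C8 and frees the C4 hydroxyl.

Step 14
Reactants: 19 ethyl (2E,6R,7S,9R,12R,13R)-7-(tert-butyldimethylsilyloxy)-6-hydroxy-2,6,12-trimethyl-9-(prop-1-en-2-yl)-12,13-bis(triethylsilyloxy)tetradec-2-enoate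
Product: 20 (2E,6R,7S,9R,12R,13R)-7-(tert-butyldimethylsilyloxy)-2,6,12-trimethyl-9-(prop-1-en-2-yl)-12,13-bis(triethylsilyloxy)tetradec-2-ene-1,6-diol
Conditions: i-Bu2AlH, CH2Cl2, −78 °C
Reagents that add atoms: none
Why: 1,2-Reduction of the enoate to the allylic alcohol turns the electron-poor alkene into one that a perrhenate ester can attack.

Step 15
Reactants: 20 (2E,6R,7S,9R,12R,13R)-7-(tert-butyldimethylsilyloxy)-2,6,12-trimethyl-9-(prop-1-en-2-yl)-12,13-bis(triethylsilyloxy)tetradec-2-ene-1,6-diol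
Product: 21 (2E,6R,7S,9R,12R,13R)-7-(tert-butyldimethylsilyloxy)-6-hydroxy-2,6,12-trimethyl-9-(prop-1-en-2-yl)-12,13-bis(triethylsilyloxy)tetradec-2-en-1-yl 2,2-dimethylpropanoate
Conditions: t-BuCOCl, pyridine, CH2Cl2, 0 °C
Reagents that add atoms: pivaloyl chloride, CC(C)(C)C(Cl)=O
Why: Selective acylation of the primary allylic hydroxyl over the tertiary one; the ester keeps C9–O from forming a perrhenate ester that would undergo 1,3-transposition.

Step 16
Reactants: 21 (2E,6R,7S,9R,12R,13R)-7-(tert-butyldimethylsilyloxy)-6-hydroxy-2,6,12-trimethyl-9-(prop-1-en-2-yl)-12,13-bis(triethylsilyloxy)tetradec-2-en-1-yl 2,2-dimethylpropanoate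
Product: 22 (2R)-2-{(2R,5R)-5-[(1S,3R,6R,7R)-1-(tert-butyldimethylsilyloxy)-6-methyl-3-(prop-1-en-2-yl)-6,7-bis(triethylsilyloxy)octyl]-5-methyloxolan-2-yl}-2-hydroxypropyl 2,2-dimethylpropanoate
Conditions: Re2O7, 2,6-lutidine, CH2Cl2, rt; aq. NaOOH work-up
Reagents that add atoms: dirhenium heptoxide, O=[Re](=O)(=O)O[Re](=O)(=O)=O
Why: Perrhenate syn-oxidative cyclisation of a 5-hydroxy alkene: the perrhenate ester of the C4 hydroxyl (heptavalent rhenium) adds [3+2] across the E alkene, so the ring oxygen bonds to C7 and an oxo oxygen to C8 on the same face. In the chair-like transition state the bulky C3 branch is pseudo-equatorial, which gives the 2,5-trans oxolane (C8 trans to the C3 branch), and the E geometry then fixes C8.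

Step 17
Reactants: 22 (2R)-2-{(2R,5R)-5-[(1S,3R,6R,7R)-1-(tert-butyldimethylsilyloxy)-6-methyl-3-(prop-1-en-2-yl)-6,7-bis(triethylsilyloxy)octyl]-5-methyloxolan-2-yl}-2-hydroxypropyl 2,2-dimethylpropanoate
Product: 23 C8 triethylsilyl ether of 22, (2R)-2-{(2R,5R)-5-[(1S,3R,6R,7R)-1-(tert-butyldimethylsilyloxy)-6-methyl-3-(prop-1-en-2-yl)-6,7-bis(triethylsilyloxy)octyl]-5-methyloxolan-2-yl}-2-(triethylsilyloxy)propyl 2,2-dimethylpropanoate
Conditions: Et3SiOTf, 2,6-lutidine, CH2Cl2, −78 to 0 °C
Reagents that add atoms: triethylsilyl trifluoromethanesulfonate, CC[Si](CC)(CC)OS(=O)(=O)C(F)(F)F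
Why: Silylation of the tertiary C8 hydroxyl, so that the later α-oxygenated aldehyde cannot undergo ketol shift or epoxide formation under base.

Step 18
Reactants: 23 C8 triethylsilyl ether of 22
Product: 24 (2R)-2-{(2R,5R)-5-[(1S,3R,6R,7R)-1-(tert-butyldimethylsilyloxy)-6-methyl-3-(prop-1-en-2-yl)-6,7-bis(triethylsilyloxy)octyl]-5-methyloxolan-2-yl}-2-(triethylsilyloxy)propan-1-ol
Conditions: i-Bu2AlH, CH2Cl2, −78 °C
Reagents that add atoms: none
Why: Reductive cleavage of the pivalate under non-basic, non-acidic conditions leaves all silyl ethers in place.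

Step 19
Reactants: 24 (2R)-2-{(2R,5R)-5-[(1S,3R,6R,7R)-1-(tert-butyldimethylsilyloxy)-6-methyl-3-(prop-1-en-2-yl)-6,7-bis(triethylsilyloxy)octyl]-5-methyloxolan-2-yl}-2-(triethylsilyloxy)propan-1-ol
Product: 25 (2R)-2-{(2R,5R)-5-[(1S,3R,6R,7R)-1-(tert-butyldimethylsilyloxy)-7-hydroxy-6-methyl-3-(prop-1-en-2-yl)-6-(triethylsilyloxy)octyl]-5-methyloxolan-2-yl}-2-(triethylsilyloxy)propan-1-ol
Conditions: PPTS, MeOH–CH2Cl2, 0 °C
Reagents that add atoms: none
Why: Acid-catalysed methanolysis removes the secondary triethylsilyl ether at C11 faster than the two tertiary triethylsilyl ethers and the hindered tert-butyldimethylsilyl ether.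

Step 20
Reactants: 25 diol with free C9 and C11 hydroxyls
Product: 26 (2S)-2-{(2R,5R)-5-[(1S,3R,6R)-1-(tert-butyldimethylsilyloxy)-6-methyl-7-oxo-3-(prop-1-en-2-yl)-6-(triethylsilyloxy)octyl]-5-methyloxolan-2-yl}-2-(triethylsilyloxy)propanal (the S descriptor at C8 is a priority change only)
Conditions: triacetoxyperiodinane DMP, NaHCO3, CH2Cl2, rt
Reagents that add atoms: none
Why: The periodinane oxidises the primary alcohol to the C9 aldehyde and the secondary alcohol to the C11 methyl ketone in one operation; neither carbonyl has an epimerisable α-centre.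

Step 21
Reactants: 26 keto aldehyde
Product: 29 (9E)-enone, (1R,3S,4R,7R,8R,12R)-3-(tert-butyldimethylsilyloxy)-4,7-epoxy-8,12-bis(triethylsilyloxy)cembra-9,15(17)-dien-11-one, via potassium aldolate 27 (not isolated), via mesylate 28 (not isolated)
Conditions: KN(SiMe3)2, THF (0.002 M), −78 °C; MsCl, −78 to 0 °C; DBU, rt
Reagents that add atoms: none
Why: Macroaldolisation closes the 14-membered ring: the only enolate possible (C10) adds to the only aldehyde (C9, no α-hydrogen). Trapping the aldolate as mesylate and E1cB elimination make the closure irreversible and give the E enone.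

Step 22
Reactants: 29 (9E)-enone
Product: 30 (1R,3S,4R,7R,8R,12R)-3-(tert-butyldimethylsilyloxy)-4,7-epoxy-8,12-bis(triethylsilyloxy)cembr-15(17)-en-11-one
Conditions: [(Ph3P)CuH]6, H2O, benzene, rt
Reagents that add atoms: none
Why: Conjugate reduction by the copper hydride reduces only the enone C=C; the isopropenyl group, which hydrogenation would also reduce, is not touched.

Step 23
Reactants: 30 macrocyclic C11 ketone
Product: 31 (1R,3S,4R,7R,8R,11R,12R)-3-(tert-butyldimethylsilyloxy)-4,7-epoxy-8,12-bis(triethylsilyloxy)cembr-15(17)-en-11-ol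
Conditions: LiBH(s-Bu)3, THF, −78 °C; aq. NH4Cl
Reagents that add atoms: none
Why: Felkin–Anh 1,2-induction: the non-chelating C12 silyloxy group stands anti to the bulky hydride, which passes the C20 methyl group and not the C13 chain; this gives the 11R carbinol.

Step 24
Reactants: 31 C11 carbinol
Product: 32 (1R,3S,4R,7R,8R,11R,12R)-3-(tert-butyldimethylsilyloxy)-4,7-epoxycembr-15(17)-ene-8,11,12-triol
Conditions: HF·pyridine, pyridine, THF, 0 °C
Reagents that add atoms: none
Why: Buffered fluoride cleaves the two triethylsilyl ethers well before the hindered secondary tert-butyldimethylsilyl ether at C3.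

Step 25
Reactants: 32 triol with the isopropenyl group
Product: 34 (1R,3S,4R,7R,8R,11R,12R)-3-(tert-butyldimethylsilyloxy)-8,11,12-trihydroxy-4,7-epoxycembr-15(17)-en-16-al, via allylic alcohol 33 (not isolated)
Conditions: SeO2 (cat.), t-BuOOH, CH2Cl2, rt; then MnO2, CH2Cl2, rt
Reagents that add atoms: selenium dioxide, O=[Se]=O; tert-butyl hydroperoxide, CC(C)(C)OO
Why: Allylic oxidation by SeO2 (ene reaction, then [2,3] shift) attacks the methyl group of the isopropenyl unit, the only alkene left; MnO2 then oxidises only the allylic alcohol to the 2-substituted acrolein.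

Step 26
Reactants: 34 enal
Product: 35 (1R,3S,4R,7R,8R,11R,12R)-3-(tert-butyldimethylsilyloxy)-8,11,12-trihydroxy-4,7-epoxycembr-15(17)-en-16-oic acid
Conditions: NaClO2, NaH2PO4, 2-methyl-2-butene, t-BuOH–H2O, rt
Reagents that add atoms: sodium chlorite, [Na+].[O-]Cl=O
Why: Pinnick oxidation converts the enal into the acrylic acid without touching the C=C or the free alcohols; the alkene scavenger removes hypochlorite.

Step 27
Reactants: 35 seco acid
Product: 37 (1R,3S,4R,7R,8R,11R,12R)-3-(tert-butyldimethylsilyloxy)-8,11-dihydroxy-4,7-epoxycembr-15(17)-en-16,12-olide, via mixed anhydride 36 (not isolated)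
Conditions: 2,4,6-Cl3C6H2COCl, Et3N, THF, rt; then DMAP, toluene (0.001 M), 80 °C
Reagents that add atoms: none
Why: Yamaguchi lactonisation: the acylpyridinium is attacked by O12 in a seven-membered closure favoured by the gem-disubstituent effect at C12. O3 is silylated, and an ester formed at O11 (eight-membered ring) can relax to the seven-membered lactone by 1,2-acyl shift.

Step 28
Reactants: 37 C3 silyl ether of the target
Product: 38 CNP0213029.1, (1R,3S,4R,7R,8R,11R,12R)-3,8,11-trihydroxy-4,7-epoxycembr-15(17)-en-16,12-olide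
Conditions: HF·pyridine, THF, 0 °C to rt
Reagents that add atoms: none
Why: Fluoride-mediated desilylation under weakly acidic, non-nucleophilic conditions frees C3–OH without conjugate addition to the acrylate and without base-induced lactone migration to O3.

## Compound list

1 | (R)-carvone, (5R)-2-methyl-5-(prop-1-en-2-yl)cyclohex-2-en-1-one | CC1=CC[C@@H](C(C)=C)CC1=O | starting material
2 | acetaldehyde | CC=O | starting material
3 | lithium (5R)-2-methyl-5-(prop-1-en-2-yl)cyclohex-1-en-1-olate | [Li]OC1=C(C)CC[C@@H](C(C)=C)C1 | intermediate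
4 | (2R,5R)-2-[(1R)-1-hydroxyethyl]-2-methyl-5-(prop-1-en-2-yl)cyclohexan-1-one | C[C@@H](O)[C@@]1(C)CC[C@@H](C(C)=C)CC1=O | intermediate
5 | (2R,5R)-2-methyl-5-(prop-1-en-2-yl)-2-[(1R)-1-(triethylsilyloxy)ethyl]cyclohexan-1-one | C[C@@H](O[Si](CC)(CC)CC)[C@@]1(C)CC[C@@H](C(C)=C)CC1=O | intermediate
6 | (4R,7R)-7-methyl-4-(prop-1-en-2-yl)-7-[(1R)-1-(triethylsilyloxy)ethyl]oxepan-2-one | C[C@@H](O[Si](CC)(CC)CC)[C@@]1(C)CC[C@@H](C(C)=C)CC(=O)O1 | intermediate
7 | (3R,6R,7R)-6-hydroxy-6-methyl-3-(prop-1-en-2-yl)-7-(triethylsilyloxy)octanal | C[C@@H](O[Si](CC)(CC)CC)[C@](C)(O)CC[C@@H](C(C)=C)CC=O | intermediate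
8 | ethyl 2-[bis(2,2,2-trifluoroethoxy)phosphoryl]propanoate | CCOC(=O)C(C)P(=O)(OCC(F)(F)F)OCC(F)(F)F | starting material
9 | ethyl (2Z,5R,8R,9R)-8-hydroxy-2,8-dimethyl-5-(prop-1-en-2-yl)-9-(triethylsilyloxy)dec-2-enoate | C[C@@H](O[Si](CC)(CC)CC)[C@](C)(O)CC[C@@H](C(C)=C)C/C=C(/C)C(=O)OCC | intermediate
10 | ethyl (2Z,5R,8R,9R)-2,8-dimethyl-5-(prop-1-en-2-yl)-8,9-bis(triethylsilyloxy)dec-2-enoate | C[C@@H](O[Si](CC)(CC)CC)[C@](C)(O[Si](CC)(CC)CC)CC[C@@H](C(C)=C)C/C=C(/C)C(=O)OCC | intermediate
11 | ethylmagnesium bromide | CC[Mg]Br | starting material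
12 | 1-[(2Z,5R,8R,9R)-8-methyl-5-(prop-1-en-2-yl)-8,9-bis(triethylsilyloxy)dec-2-en-2-yl]cyclopropan-1-ol | C[C@@H](O[Si](CC)(CC)CC)[C@](C)(O[Si](CC)(CC)CC)CC[C@@H](C(C)=C)C/C=C(/C)C1(O)CC1 | intermediate
13 | 1-{(2S,3S)-2-methyl-3-[(2R,5R,6R)-5-methyl-2-(prop-1-en-2-yl)-5,6-bis(triethylsilyloxy)heptyl]oxiran-2-yl}cyclopropan-1-ol | C[C@@H](O[Si](CC)(CC)CC)[C@](C)(O[Si](CC)(CC)CC)CC[C@@H](C(C)=C)C[C@@H]1O[C@]1(C)C2(O)CC2 | intermediate
14 | (2R)-2-[(1S,3R,6R,7R)-1-hydroxy-6-methyl-3-(prop-1-en-2-yl)-6,7-bis(triethylsilyloxy)octyl]-2-methylcyclobutan-1-one | C[C@@H](O[Si](CC)(CC)CC)[C@](C)(O[Si](CC)(CC)CC)CC[C@@H](C(C)=C)C[C@H](O)[C@@]1(C)CCC1=O | intermediate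
15 | (2R)-2-[(1S,3R,6R,7R)-1-(tert-butyldimethylsilyloxy)-6-methyl-3-(prop-1-en-2-yl)-6,7-bis(triethylsilyloxy)octyl]-2-methylcyclobutan-1-one | C[C@@H](O[Si](CC)(CC)CC)[C@](C)(O[Si](CC)(CC)CC)CC[C@@H](C(C)=C)C[C@H](O[Si](C)(C)C(C)(C)C)[C@@]1(C)CCC1=O | intermediate
16 | (5R)-5-[(1S,3R,6R,7R)-1-(tert-butyldimethylsilyloxy)-6-methyl-3-(prop-1-en-2-yl)-6,7-bis(triethylsilyloxy)octyl]-5-methyloxolan-2-one | C[C@@H](O[Si](CC)(CC)CC)[C@](C)(O[Si](CC)(CC)CC)CC[C@@H](C(C)=C)C[C@H](O[Si](C)(C)C(C)(C)C)[C@@]1(C)CCC(=O)O1 | intermediate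
17 | (5R)-5-[(1S,3R,6R,7R)-1-(tert-butyldimethylsilyloxy)-6-methyl-3-(prop-1-en-2-yl)-6,7-bis(triethylsilyloxy)octyl]-5-methyloxolan-2-ol, both anomers | C[C@@H](O[Si](CC)(CC)CC)[C@](C)(O[Si](CC)(CC)CC)CC[C@@H](C(C)=C)C[C@H](O[Si](C)(C)C(C)(C)C)[C@@]1(C)CCC(O)O1 | intermediate
18 | ethyl 2-(triphenyl-λ5-phosphanylidene)propanoate | CCOC(=O)C(C)=P(c1ccccc1)(c1ccccc1)c1ccccc1 | starting material
19 | ethyl (2E,6R,7S,9R,12R,13R)-7-(tert-butyldimethylsilyloxy)-6-hydroxy-2,6,12-trimethyl-9-(prop-1-en-2-yl)-12,13-bis(triethylsilyloxy)tetradec-2-enoate | C[C@@H](O[Si](CC)(CC)CC)[C@](C)(O[Si](CC)(CC)CC)CC[C@@H](C(C)=C)C[C@H](O[Si](C)(C)C(C)(C)C)[C@](C)(O)CC/C=C(\C)C(=O)OCC | intermediate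
20 | (2E,6R,7S,9R,12R,13R)-7-(tert-butyldimethylsilyloxy)-2,6,12-trimethyl-9-(prop-1-en-2-yl)-12,13-bis(triethylsilyloxy)tetradec-2-ene-1,6-diol | C[C@@H](O[Si](CC)(CC)CC)[C@](C)(O[Si](CC)(CC)CC)CC[C@@H](C(C)=C)C[C@H](O[Si](C)(C)C(C)(C)C)[C@](C)(O)CC/C=C(\C)CO | intermediate
21 | (2E,6R,7S,9R,12R,13R)-7-(tert-butyldimethylsilyloxy)-6-hydroxy-2,6,12-trimethyl-9-(prop-1-en-2-yl)-12,13-bis(triethylsilyloxy)tetradec-2-en-1-yl 2,2-dimethylpropanoate | C[C@@H](O[Si](CC)(CC)CC)[C@](C)(O[Si](CC)(CC)CC)CC[C@@H](C(C)=C)C[C@H](O[Si](C)(C)C(C)(C)C)[C@](C)(O)CC/C=C(\C)COC(=O)C(C)(C)C | intermediate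
22 | (2R)-2-{(2R,5R)-5-[(1S,3R,6R,7R)-1-(tert-butyldimethylsilyloxy)-6-methyl-3-(prop-1-en-2-yl)-6,7-bis(triethylsilyloxy)octyl]-5-methyloxolan-2-yl}-2-hydroxypropyl 2,2-dimethylpropanoate | C[C@@H](O[Si](CC)(CC)CC)[C@](C)(O[Si](CC)(CC)CC)CC[C@@H](C(C)=C)C[C@H](O[Si](C)(C)C(C)(C)C)[C@@]1(C)CC[C@@H](O1)[C@](C)(O)COC(=O)C(C)(C)C | intermediate
23 | C8 triethylsilyl ether of 22 | C[C@@H](O[Si](CC)(CC)CC)[C@](C)(O[Si](CC)(CC)CC)CC[C@@H](C(C)=C)C[C@H](O[Si](C)(C)C(C)(C)C)[C@@]1(C)CC[C@@H](O1)[C@](C)(O[Si](CC)(CC)CC)COC(=O)C(C)(C)C | intermediate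
24 | (2R)-2-{(2R,5R)-5-[(1S,3R,6R,7R)-1-(tert-butyldimethylsilyloxy)-6-methyl-3-(prop-1-en-2-yl)-6,7-bis(triethylsilyloxy)octyl]-5-methyloxolan-2-yl}-2-(triethylsilyloxy)propan-1-ol | C[C@@H](O[Si](CC)(CC)CC)[C@](C)(O[Si](CC)(CC)CC)CC[C@@H](C(C)=C)C[C@H](O[Si](C)(C)C(C)(C)C)[C@@]1(C)CC[C@@H](O1)[C@](C)(O[Si](CC)(CC)CC)CO | intermediate
25 | (2R)-2-{(2R,5R)-5-[(1S,3R,6R,7R)-1-(tert-butyldimethylsilyloxy)-7-hydroxy-6-methyl-3-(prop-1-en-2-yl)-6-(triethylsilyloxy)octyl]-5-methyloxolan-2-yl}-2-(triethylsilyloxy)propan-1-ol | C[C@@H](O)[C@](C)(O[Si](CC)(CC)CC)CC[C@@H](C(C)=C)C[C@H](O[Si](C)(C)C(C)(C)C)[C@@]1(C)CC[C@@H](O1)[C@](C)(O[Si](CC)(CC)CC)CO | intermediate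
26 | (2S)-2-{(2R,5R)-5-[(1S,3R,6R)-1-(tert-butyldimethylsilyloxy)-6-methyl-7-oxo-3-(prop-1-en-2-yl)-6-(triethylsilyloxy)octyl]-5-methyloxolan-2-yl}-2-(triethylsilyloxy)propanal | CC(=O)[C@](C)(O[Si](CC)(CC)CC)CC[C@@H](C(C)=C)C[C@H](O[Si](C)(C)C(C)(C)C)[C@@]1(C)CC[C@@H](O1)[C@](C)(O[Si](CC)(CC)CC)C=O | intermediate
27 | potassium aldolate, 9-oxido-11-ketone of the macrocycle (both C9 epimers, C9 drawn without configuration) | O=C1CC([O-])[C@@](C)(O[Si](CC)(CC)CC)[C@H]2CC[C@@](C)(O2)[C@@H](O[Si](C)(C)C(C)(C)C)C[C@H](C(C)=C)CC[C@@]1(C)O[Si](CC)(CC)CC.[K+] | intermediate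
28 | C9 methanesulfonate of the macrocyclic aldol (both C9 epimers) | O=C1CC(OS(C)(=O)=O)[C@@](C)(O[Si](CC)(CC)CC)[C@H]2CC[C@@](C)(O2)[C@@H](O[Si](C)(C)C(C)(C)C)C[C@H](C(C)=C)CC[C@@]1(C)O[Si](CC)(CC)CC | intermediate
29 | (1R,3S,4R,7R,8R,12R,9E)-3-(tert-butyldimethylsilyloxy)-4,7-epoxy-8,12-bis(triethylsilyloxy)cembra-9,15(17)-dien-11-one | O=C1/C=C/[C@@](C)(O[Si](CC)(CC)CC)[C@H]2CC[C@@](C)(O2)[C@@H](O[Si](C)(C)C(C)(C)C)C[C@H](C(C)=C)CC[C@@]1(C)O[Si](CC)(CC)CC | intermediate
30 | (1R,3S,4R,7R,8R,12R)-3-(tert-butyldimethylsilyloxy)-4,7-epoxy-8,12-bis(triethylsilyloxy)cembr-15(17)-en-11-one | O=C1CC[C@@](C)(O[Si](CC)(CC)CC)[C@H]2CC[C@@](C)(O2)[C@@H](O[Si](C)(C)C(C)(C)C)C[C@H](C(C)=C)CC[C@@]1(C)O[Si](CC)(CC)CC | intermediate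
31 | (1R,3S,4R,7R,8R,11R,12R)-3-(tert-butyldimethylsilyloxy)-4,7-epoxy-8,12-bis(triethylsilyloxy)cembr-15(17)-en-11-ol | O[C@@H]1CC[C@@](C)(O[Si](CC)(CC)CC)[C@H]2CC[C@@](C)(O2)[C@@H](O[Si](C)(C)C(C)(C)C)C[C@H](C(C)=C)CC[C@@]1(C)O[Si](CC)(CC)CC | intermediate
32 | (1R,3S,4R,7R,8R,11R,12R)-3-(tert-butyldimethylsilyloxy)-4,7-epoxycembr-15(17)-ene-8,11,12-triol | O[C@@H]1CC[C@@](C)(O)[C@H]2CC[C@@](C)(O2)[C@@H](O[Si](C)(C)C(C)(C)C)C[C@H](C(C)=C)CC[C@@]1(C)O | intermediate
33 | (1R,3S,4R,7R,8R,11R,12R)-3-(tert-butyldimethylsilyloxy)-4,7-epoxycembr-15(17)-ene-8,11,12,16-tetrol | O[C@@H]1CC[C@@](C)(O)[C@H]2CC[C@@](C)(O2)[C@@H](O[Si](C)(C)C(C)(C)C)C[C@H](C(CO)=C)CC[C@@]1(C)O | intermediate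
34 | (1R,3S,4R,7R,8R,11R,12R)-3-(tert-butyldimethylsilyloxy)-8,11,12-trihydroxy-4,7-epoxycembr-15(17)-en-16-al | O[C@@H]1CC[C@@](C)(O)[C@H]2CC[C@@](C)(O2)[C@@H](O[Si](C)(C)C(C)(C)C)C[C@H](C(C=O)=C)CC[C@@]1(C)O | intermediate
35 | (1R,3S,4R,7R,8R,11R,12R)-3-(tert-butyldimethylsilyloxy)-8,11,12-trihydroxy-4,7-epoxycembr-15(17)-en-16-oic acid | O[C@@H]1CC[C@@](C)(O)[C@H]2CC[C@@](C)(O2)[C@@H](O[Si](C)(C)C(C)(C)C)C[C@H](C(=C)C(O)=O)CC[C@@]1(C)O | intermediate
36 | mixed anhydride of 35 with 2,4,6-trichlorobenzoic acid | O[C@@H]1CC[C@@](C)(O)[C@H]2CC[C@@](C)(O2)[C@@H](O[Si](C)(C)C(C)(C)C)C[C@H](C(=C)C(=O)OC(=O)c3c(Cl)cc(Cl)cc3Cl)CC[C@@]1(C)O | intermediate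
37 | (1R,3S,4R,7R,8R,11R,12R)-3-(tert-butyldimethylsilyloxy)-8,11-dihydroxy-4,7-epoxycembr-15(17)-en-16,12-olide | C=C1C(=O)O[C@]2(C)CC[C@@H]1C[C@H](O[Si](C)(C)C(C)(C)C)[C@@]1(C)CC[C@@H](O1)[C@](C)(O)CC[C@H]2O | intermediate
38 | CNP0213029.1, (1R,3S,4R,7R,8R,11R,12R)-3,8,11-trihydroxy-4,7-epoxycembr-15(17)-en-16,12-olide | C=C1C(=O)O[C@]2(C)CC[C@@H]1C[C@H](O)[C@@]1(C)CC[C@@H](O1)[C@](C)(O)CC[C@H]2O | target

## Step count and least certain steps

Total: 28 steps. Longest linear sequence: 28 steps from 1; the route is linear, and 2, 8, 11 and 18 are purchased.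

**Step 9 (key step).** The risk is ionisation at C4 that runs ahead of the 1,2-shift. That would allow a hydride shift from C3, capture of C4 by the isopropenyl π bond, or loss of a silyl ether, and would erode the C4 configuration. Fallback, from 13 back to 14: the cyclopropanol is silylated (Me3SiCl, imidazole) to the trimethylsilyl ether of 13, F1. This is rearranged with TiCl4 at −78 °C as a silyl-transfer semipinacol, in which the silyl group passes to the epoxide oxygen, to give the C3-trimethylsilyloxy cyclobutanone F2. K2CO3 in MeOH then gives 14. The trigger is changed: no free proton is present and the migrating bond is pushed by a silyloxy group.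

**Step 3.** The risk is slow peroxide addition to the hindered α-quaternary ketone, so that desilylation and retro-aldol cleavage under the silyl triflate compete. Fallback, from 5 back to 6: the peracid is allowed to epoxidise. Excess CF3CO3H with Na2HPO4 gives the epoxy lactone F3 (ring expansion plus epoxidation of the isopropenyl group). The epoxide is then deoxygenated with Ph3P=Se and CF3CO2H to return the alkene of 6.

**Step 7.** The risk is reaction of the titanacyclopropane with the conjugated alkene (conjugate reduction or Z/E isomerisation) instead of the ester carbonyl. Fallback, from 7 back to 12, without an ester: Stork–Zhao olefination of 7 with Ph3P=C(I)CH3 gives the (Z)-vinyl iodide F4. Silylation with Et3SiOTf gives the bis-silyl ether F5. Iodine–lithium exchange (t-BuLi, −78 °C) and addition to cyclopropanone, released in situ from 1-ethoxycyclopropan-1-ol and MeMgBr, give 12.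

**Step 21.** The risk is intermolecular aldol addition, or reversal of the macroaldol before the aldolate is trapped. Fallback, from 26 back to 29, by an intramolecular Reformatsky closure: LiN(SiMe3)2 with Me3SiCl gives the kinetic silyl enol ether F6. N-Bromosuccinimide gives the bromomethyl ketone F7. SmI2 in THF at high dilution and −78 °C gives the macrocyclic β-hydroxy ketone F8. Mesylation and DBU then give 29 by way of 28.

**Step 23.** The risk is poor facial selectivity, because the macrocycle may not allow the C12–O bond to stand anti to the incoming hydride. Fallback, from 30 back to 31: substrate control is replaced by reagent control. Corey–Bakshi–Shibata reduction with the (S)-methyl oxazaborolidine and catecholborane is used (not BH3, which would hydroborate the isopropenyl group); the catalyst differentiates the quaternary C12 from the C10 methylene. No new compound is made.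

**Step 27.** The risk is slow acylation of the tertiary hydroxyl, so that oligomerisation, acylation at O11 or conjugate addition of DMAP to the activated acrylate take over. Fallback, from 32 back to 37, through a ketene, which acylates tertiary alcohols readily:
- Ozonolysis (O3, then Me2S) of the isopropenyl group gives the methyl ketone F9.
- Detrifluoroacetylative diazo transfer (LiN(SiMe3)2, CF3CO2CH2CF3; then MsN3, Et3N) gives the diazoketone F10.
- Photochemical Wolff rearrangement at high dilution gives a ketene that is trapped by O12 as the saturated seven-membered lactone F11.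
- LiN(i-Pr)2 and Me2N=CH2+ I− give the Mannich base F12, which after MeI and NaHCO3 gives 37.

## Further compounds

F1 | step 9 | trimethylsilyl ether of 13, 1-(trimethylsilyloxy)cyclopropyl epoxide | C[C@@H](O[Si](CC)(CC)CC)[C@](C)(O[Si](CC)(CC)CC)CC[C@@H](C(C)=C)C[C@@H]1O[C@]1(C)C2(O[Si](C)(C)C)CC2
F2 | step 9 | C3 trimethylsilyl ether of 14 | C[C@@H](O[Si](CC)(CC)CC)[C@](C)(O[Si](CC)(CC)CC)CC[C@@H](C(C)=C)C[C@H](O[Si](C)(C)C)[C@@]1(C)CCC1=O
F3 | step 3 | epoxy lactone, (4R,7R)-7-methyl-4-(2-methyloxiran-2-yl)-7-[(1R)-1-(triethylsilyloxy)ethyl]oxepan-2-one (both epoxide epimers) | C[C@@H](O[Si](CC)(CC)CC)[C@@]1(C)CC[C@@H](C2(C)CO2)CC(=O)O1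
F4 | step 7 | (2R,3R,6R,8Z)-9-iodo-3-methyl-6-(prop-1-en-2-yl)-2-(triethylsilyloxy)dec-8-en-3-ol | C[C@@H](O[Si](CC)(CC)CC)[C@](C)(O)CC[C@@H](C(C)=C)C/C=C(/C)I
F5 | step 7 | triethylsilyl ether of F4, (Z)-vinyl iodide with both silyl ethers | C[C@@H](O[Si](CC)(CC)CC)[C@](C)(O[Si](CC)(CC)CC)CC[C@@H](C(C)=C)C/C=C(/C)I
F6 | step 21 | C10=C11 trimethylsilyl enol ether of 26 | C=C(O[Si](C)(C)C)[C@](C)(O[Si](CC)(CC)CC)CC[C@@H](C(C)=C)C[C@H](O[Si](C)(C)C(C)(C)C)[C@@]1(C)CC[C@@H](O1)[C@](C)(O[Si](CC)(CC)CC)C=O
F7 | step 21 | C10 bromide of 26 (bromomethyl ketone) | BrCC(=O)[C@](C)(O[Si](CC)(CC)CC)CC[C@@H](C(C)=C)C[C@H](O[Si](C)(C)C(C)(C)C)[C@@]1(C)CC[C@@H](O1)[C@](C)(O[Si](CC)(CC)CC)C=O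
F8 | step 21 | macrocyclic 9-hydroxy-11-ketone (both C9 epimers) | O=C1CC(O)[C@@](C)(O[Si](CC)(CC)CC)[C@H]2CC[C@@](C)(O2)[C@@H](O[Si](C)(C)C(C)(C)C)C[C@H](C(C)=C)CC[C@@]1(C)O[Si](CC)(CC)CC
F0 | step 23 | none | none
F9 | step 27 | C1 acetyl compound (methyl ketone from ozonolysis of 32) | O[C@@H]1CC[C@@](C)(O)[C@H]2CC[C@@](C)(O2)[C@@H](O[Si](C)(C)C(C)(C)C)C[C@H](C(C)=O)CC[C@@]1(C)O
F10 | step 27 | C1 diazoacetyl compound | O[C@@H]1CC[C@@](C)(O)[C@H]2CC[C@@](C)(O2)[C@@H](O[Si](C)(C)C(C)(C)C)C[C@H](C(=O)C=[N+]=[N-])CC[C@@]1(C)O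
F11 | step 27 | 15,17-dihydro-17-nor lactone (saturated seven-membered lactone, C3 silyl ether) | O[C@@H]1CC[C@@](C)(O)[C@H]2CC[C@@](C)(O2)[C@@H](O[Si](C)(C)C(C)(C)C)C[C@H]3CC[C@@]1(C)OC(=O)C3
F12 | step 27 | α-(dimethylaminomethyl) lactone (Mannich base, both C15 epimers) | O[C@@H]1CC[C@@](C)(O)[C@H]2CC[C@@](C)(O2)[C@@H](O[Si](C)(C)C(C)(C)C)C[C@H]3CC[C@@]1(C)OC(=O)C3CN(C)C
A1 | alternative 1 | seco C12 methyl ketone/C11 aldehyde | CC(=O)CC[C@@H](C(C)=C)C[C@H](O[Si](C)(C)C(C)(C)C)[C@@]1(C)CC[C@@H](O1)[C@](C)(O[Si](CC)(CC)CC)CCC=O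
A2 | alternative 1 | macrocyclic C11,C12-diol with the C1 isopropenyl group | O[C@]2(C)CC[C@@H](C(C)=C)C[C@H](O[Si](C)(C)C(C)(C)C)[C@@]1(C)CC[C@@H](O1)[C@](C)(O[Si](CC)(CC)CC)CC[C@H]2O
A3 | alternative 2 | C2–C9 hydroxy alkene (C2,C3 acetonide, C9 pivalate) | C1[C@H](OC(C)(C)O1)[C@](C)(O)CC/C=C(\C)COC(=O)C(C)(C)C
A4 | alternative 2 | C2–C9 oxolane fragment with C3, C4, C7 and C8 set | C1[C@H](OC(C)(C)O1)[C@@]2(C)CC[C@@H](O2)[C@](C)(O)COC(=O)C(C)(C)C
A5 | alternative 3 | 2,2,5-trisubstituted cyclohexanone carrying C1, C11 and C12 | O=C1C[C@@H](CCO[Si](C)(C)C(C)(C)C)CC[C@]1(C)[C@H](O[Si](CC)(CC)CC)CCOCc1ccccc1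
A6 | alternative 3 | seven-membered lactone carrying C1, C11 and C12 | O=C1C[C@@H](CCO[Si](C)(C)C(C)(C)C)CC[C@](O1)(C)[C@H](O[Si](CC)(CC)CC)CCOCc1ccccc1
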